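**Retrosynthetic overview**
1. The 10-membered carbocycle is closed last, at C3–C4, by intramolecular Nozaki–Hiyama–Kishi addition of a Z alkenyl iodide to a cis-epoxy aldehyde (sets C4).
2. The lactone C1–O bond is made with inversion by Mitsunobu esterification of an erythro epoxy alcohol with acrylic acid; in the same flask a phosphine closes the lactone by 5-exo opening of the C9–C10 oxirane (sets C10, frees C9–OH for the angelate).
3. The epoxy alcohol comes from Sharpless epoxidation of a divinyl carbinol, made by asymmetric addition of an alkenylzinc (from a terminal alkyne) to (Z)-3-iodobut-2-enal.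
4. The alkyne comes from neryl acetate (ozonolysis, Ohira–Bestmann homologation, Sharpless epoxidation for C5/C6, silylation); the iodoenal comes from but-2-yn-1-ol.
5. Ring order: C5–C6 oxirane → C9–C10 oxirane (consumed) → γ-lactone → 10-membered ring.

Assumption (locants used below): C1 = lactone O–CH, C2=C3(Me), C4 = carbinol, C5–C6(Me) = oxirane, C7, C8, C9 = angelate carbon, C10 = ring-fusion CH. The given SMILES then reads 1S,4R,5R,6S,9R,10R, with a Z C2=C3 alkene, a cis oxirane and a cis-fused lactone.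

**Step 1**
Reactants: 1 neryl acetate
Product: 3 (2Z)-3-methyl-6-oxohex-2-en-1-yl acetate, via secondary ozonide 2 (not isolated)
Conditions: O3 (1.0 equiv), CH2Cl2–pyridine, −78 °C; Me2S, −78 °C → rt
Reagents that add atoms: ozone, [O-][O+]=O
Why: Chemoselective ozonolysis with reductive work-up: electrophilic ozone cleaves the electron-rich 6,7-alkene faster than the 2,3-alkene deactivated by the allylic acetate, and the Z alkene is untouched.

**Step 2**
Reactants: 3 (2Z)-3-methyl-6-oxohex-2-en-1-yl acetate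
Product: 5 (2Z)-3-methylhept-2-en-6-yn-1-ol, via enyne acetate 4 (not isolated)
Conditions: dimethyl (1-diazo-2-oxopropyl)phosphonate, K2CO3, MeOH, 0 °C → rt
Reagents that add atoms: dimethyl (1-diazo-2-oxopropyl)phosphonate, CC(=O)C(=[N+]=[N-])P(=O)(OC)OC
Why: Ohira–Bestmann (Seyferth–Gilbert) homologation turns the aldehyde into the terminal alkyne that supplies C10, and the same K2CO3/MeOH medium removes the acetate by transesterification.

**Step 3**
Reactants: 5 (2Z)-3-methylhept-2-en-6-yn-1-ol
Product: 6 [(2R,3S)-3-(but-3-yn-1-yl)-3-methyloxiran-2-yl]methanol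
Conditions: Ti(OiPr)4 (10 mol%), D-(−)-diethyl tartrate (13 mol%), t-BuOOH, 4 Å MS, CH2Cl2, −20 °C
Reagents that add atoms: tert-butyl hydroperoxide, CC(C)(C)OO
Why: Sharpless asymmetric epoxidation of the Z trisubstituted allylic alcohol; the D-(−)-tartrate titanium complex delivers oxygen to the face that gives the (2R,3S) cis-oxirane, fixing C5 and C6.

**Step 4**
Reactants: 6 [(2R,3S)-3-(but-3-yn-1-yl)-3-methyloxiran-2-yl]methanol
Product: 7 TES ether of 6
Conditions: Et3SiCl, imidazole, CH2Cl2, 0 °C
Reagents that add atoms: chlorotriethylsilane, CC[Si](Cl)(CC)CC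
Why: Standard silylation; the primary TES ether masks C4–OH through the organometallic steps and can later be oxidised directly to the aldehyde.

**Step 5**
Reactants: 8 but-2-yn-1-ol
Product: 10 (2Z)-3-iodobut-2-en-1-ol, via cyclic alkenylalanate 9 (not isolated)
Conditions: NaAlH2(OCH2CH2OMe)2, THF, 0 °C → rt; then I2, −78 → 0 °C
Reagents that add atoms: iodine, II
Why: Hydroxyl-directed trans-hydroalumination places aluminium on C3 in a five-membered alanate, and iodinolysis with retention gives only the Z alkenyl iodide.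

**Step 6**
Reactants: 10 (2Z)-3-iodobut-2-en-1-ol
Product: 11 (2Z)-3-iodobut-2-enal
Conditions: MnO2, CH2Cl2, rt
Reagents that add atoms: none
Why: MnO2 oxidation of an allylic alcohol under neutral conditions that do not isomerise the Z iodoalkene.

**Step 7**
Reactants: 7 TES ether of 6; 11 (2Z)-3-iodobut-2-enal
Product: 14 (4S)-divinyl carbinol (2Z,4S,5E)-2-iodo-8-[(2S,3R)-2-methyl-3-{[(triethylsilyl)oxy]methyl}oxiran-2-yl]octa-2,5-dien-4-ol, via alkenylborane 12 (not isolated), via alkenylzinc 13 (not isolated)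
Conditions: Cy2BH, toluene, 0 °C → rt; Me2Zn, −78 °C; (−)-MIB (5 mol%), then 11, −20 °C
Reagents that add atoms: none
Why: Hydroboration then boron-to-zinc transmetalation gives an (E)-alkenylzinc, and its (−)-MIB-catalysed asymmetric 1,2-addition to the enal on the Si face sets the (S)-carbinol at C1 and the E C9=C10 alkene.

**Step 8**
Reactants: 14 (4S)-divinyl carbinol
Product: 15 erythro epoxy alcohol (1R,2Z)-3-iodo-1-[(2R,3R)-3-(2-{(2S,3R)-2-methyl-3-[(triethylsilyloxy)methyl]oxiran-2-yl}ethyl)oxiran-2-yl]but-2-en-1-ol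
Conditions: Ti(OiPr)4 (20 mol%), D-(−)-diisopropyl tartrate (24 mol%), t-BuOOH, 4 Å MS, CH2Cl2, −20 °C
Reagents that add atoms: tert-butyl hydroperoxide, CC(C)(C)OO
Why: Sharpless epoxidation in its matched, hydroxyl-directed mode: the D-(−)-tartrate catalyst epoxidises only the E allylic alkene of the (S)-alcohol (the Z iodoalkene is inert) and gives the erythro trans-epoxy alcohol, fixing C9 and C10.

**Step 9**
Reactants: 15 erythro epoxy alcohol; 16 acrylic acid
Product: 18 lactone alcohol (4R,5R)-4-[(1R)-1-hydroxy-3-{(2S,3R)-2-methyl-3-[(triethylsilyloxy)methyl]oxiran-2-yl}propyl]-5-[(1Z)-2-iodoprop-1-en-1-yl]-3-methylideneoxolan-2-one, via threo acrylate ester 17 (not isolated)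
Conditions: PPh3, DIAD, toluene, 0 °C → rt; then PMe3 (0.5 equiv), t-BuOH, 45 °C; Et3N-buffered work-up, crude product used at once
Reagents that add atoms: none
Why: Proposed new method: a one-pot C–O/C–C lactone annulation. Mitsunobu esterification with acrylic acid forms the lactone C1–O bond by SN2 inversion (erythro → threo, setting C1); PMe3 then adds to the acrylate and the phosphonium enolate opens the adjacent oxirane at C10 by 5-exo SN2 attack (inversion, giving the cis-disubstituted lactone and C9–OH), after which the C9 alkoxide relays the α-proton and PMe3 is eliminated to unveil the exo-methylene. The closest known reactions are the Mitsunobu inversion of epoxy alcohols and the phosphine-mediated intramolecular Morita–Baylis–Hillman alkylation of enones by epoxides, here extended to an acrylate ester tether that closes a γ-lactone.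

**Step 10**
Reactants: 18 lactone alcohol; 19 angelic acid
Product: 21 C9 angelate of 18, via mixed anhydride 20 (not isolated)
Conditions: 19, 2,4,6-trichlorobenzoyl chloride, Et3N, toluene, rt; then 18, DMAP (cat.), rt
Reagents that add atoms: none
Why: Yamaguchi esterification through the mixed anhydride acylates C9–OH with retention and without Z→E isomerisation of the angelate, under basic conditions that spare the oxirane.

**Step 11**
Reactants: 21 C9 angelate of 18
Product: 23 cis-epoxy aldehyde, via alkoxysulfonium chloride 22 (not isolated)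
Conditions: (COCl)2, DMSO, CH2Cl2, −78 → −40 °C; Et3N, −78 → 0 °C
Reagents that add atoms: none
Why: Under Swern conditions a primary TES ether is cleaved by the chlorosulfonium reagent and oxidised in the same operation, giving the aldehyde without a separate desilylation and without touching any stereocentre.

**Step 12**
Reactants: 23 cis-epoxy aldehyde
Product: 25 target CNP0500828.1, via alkenylchromium dichloride 24 (not isolated)
Conditions: CrCl2 (10 equiv), NiCl2 (1 mol%), DMSO–THF 3:1, 2 mM, rt
Reagents that add atoms: none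
Why: Intramolecular Nozaki–Hiyama–Kishi reaction: the alkenylchromium forms with retention of the Z geometry and adds chemoselectively to the aldehyde to close the 10-membered ring, and Felkin–Anh attack anti to the oxirane C–O bond gives the erythro (4R) alcohol.

**Compound list**
1 | neryl acetate, (2Z)-3,7-dimethylocta-2,6-dien-1-yl acetate | CC(C)=CCC/C(C)=C\COC(C)=O | starting material
2 | secondary ozonide, (2Z)-5-(5,5-dimethyl-1,2,4-trioxolan-3-yl)-3-methylpent-2-en-1-yl acetate (ring CH as a mixture) | CC1(C)OOC(CC/C(C)=C\COC(C)=O)O1 | intermediate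
3 | (2Z)-3-methyl-6-oxohex-2-en-1-yl acetate | O=CCC/C(C)=C\COC(C)=O | intermediate
4 | enyne acetate, (2Z)-3-methylhept-2-en-6-yn-1-yl acetate | C#CCC/C(C)=C\COC(C)=O | intermediate
5 | (2Z)-3-methylhept-2-en-6-yn-1-ol | C#CCC/C(C)=C\CO | intermediate
6 | [(2R,3S)-3-(but-3-yn-1-yl)-3-methyloxiran-2-yl]methanol | OC[C@H]1O[C@@]1(C)CCC#C | intermediate
7 | TES ether of 6, {[(2R,3S)-3-(but-3-yn-1-yl)-3-methyloxiran-2-yl]methoxy}triethylsilane | CC[Si](CC)(CC)OC[C@H]1O[C@@]1(C)CCC#C | intermediate
8 | but-2-yn-1-ol | CC#CCO | starting material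
9 | cyclic alkenylalanate, sodium 2,2-bis(2-methoxyethoxy)-3-methyl-2,5-dihydro-1,2-oxaluminol-2-uide | CC1=CCO[Al-]1(OCCOC)OCCOC.[Na+] | intermediate
10 | (2Z)-3-iodobut-2-en-1-ol | C/C(I)=C/CO | intermediate
11 | (2Z)-3-iodobut-2-enal | C/C(I)=C/C=O | intermediate
12 | (E)-alkenyl(dicyclohexyl)borane from 7 | CC[Si](CC)(CC)OC[C@H]1O[C@@]1(C)CC/C=C/B(C1CCCCC1)C1CCCCC1 | intermediate
13 | (E)-alkenyl(methyl)zinc from 7 | CC[Si](CC)(CC)OC[C@H]1O[C@@]1(C)CC/C=C/[Zn]C | intermediate
14 | (2Z,4S,5E)-2-iodo-8-[(2S,3R)-2-methyl-3-{[(triethylsilyl)oxy]methyl}oxiran-2-yl]octa-2,5-dien-4-ol | O[C@H](/C=C(/C)I)/C=C/CC[C@]1(C)O[C@@H]1CO[Si](CC)(CC)CC | intermediate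
15 | erythro epoxy alcohol, (1R,2Z)-3-iodo-1-[(2R,3R)-3-(2-{(2S,3R)-2-methyl-3-[(triethylsilyloxy)methyl]oxiran-2-yl}ethyl)oxiran-2-yl]but-2-en-1-ol | O[C@H](/C=C(/C)I)[C@H]1O[C@@H]1CC[C@]2(C)O[C@@H]2CO[Si](CC)(CC)CC | intermediate
16 | acrylic acid | C=CC(=O)O | starting material
17 | threo acrylate (C1 inverted), (1S,2Z)-3-iodo-1-[(2S,3R)-3-(2-{(2S,3R)-2-methyl-3-[(triethylsilyloxy)methyl]oxiran-2-yl}ethyl)oxiran-2-yl]but-2-en-1-yl prop-2-enoate | C=CC(=O)O[C@@H](/C=C(/C)I)[C@H]1O[C@@H]1CC[C@]2(C)O[C@@H]2CO[Si](CC)(CC)CC | intermediate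
18 | lactone alcohol, (4R,5R)-4-[(1R)-1-hydroxy-3-{(2S,3R)-2-methyl-3-[(triethylsilyloxy)methyl]oxiran-2-yl}propyl]-5-[(1Z)-2-iodoprop-1-en-1-yl]-3-methylideneoxolan-2-one | C=C1C(=O)O[C@@H](/C=C(/C)I)[C@H]1[C@H](O)CC[C@]2(C)O[C@@H]2CO[Si](CC)(CC)CC | intermediate
19 | angelic acid, (2Z)-2-methylbut-2-enoic acid | C/C=C(/C)C(=O)O | starting material
20 | mixed anhydride, (2Z)-2-methylbut-2-enoic 2,4,6-trichlorobenzoic anhydride | C/C=C(/C)C(=O)OC(=O)c1c(Cl)cc(Cl)cc1Cl | intermediate
21 | (1R)-1-[(2R,3R)-2-[(1Z)-2-iodoprop-1-en-1-yl]-4-methylidene-5-oxooxolan-3-yl]-3-[(2S,3R)-2-methyl-3-{[(triethylsilyl)oxy]methyl}oxiran-2-yl]propyl (2Z)-2-methylbut-2-enoate | C=C1C(=O)O[C@@H](/C=C(/C)I)[C@H]1[C@H](OC(=O)/C(C)=C\C)CC[C@]2(C)O[C@@H]2CO[Si](CC)(CC)CC | intermediate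
22 | alkoxysulfonium chloride, the O-dimethylsulfonio analogue of 21 (Et3Si replaced by Me2S+) | C=C1C(=O)O[C@@H](/C=C(/C)I)[C@H]1[C@H](OC(=O)/C(C)=C\C)CC[C@]2(C)O[C@@H]2CO[S+](C)C.[Cl-] | intermediate
23 | (1R)-3-[(2S,3S)-3-formyl-2-methyloxiran-2-yl]-1-[(2R,3R)-2-[(1Z)-2-iodoprop-1-en-1-yl]-4-methylidene-5-oxooxolan-3-yl]propyl (2Z)-2-methylbut-2-enoate | C=C1C(=O)O[C@@H](/C=C(/C)I)[C@H]1[C@H](OC(=O)/C(C)=C\C)CC[C@]2(C)O[C@@H]2C=O | intermediate
24 | alkenylchromium dichloride, 23 with CrCl2 in place of iodine | C=C1C(=O)O[C@@H](/C=C(/C)[Cr](Cl)Cl)[C@H]1[C@H](OC(=O)/C(C)=C\C)CC[C@]2(C)O[C@@H]2C=O | intermediate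
25 | CNP0500828.1: (1S,2Z,4R,5R,6S,9R,10R) 10-membered-ring cis-fused α-methylene-γ-lactone with 4-OH, 5,6-oxirane, 3- and 6-methyl, 9-O-angelate (locants as defined above) | C=C1C(=O)O[C@H]2/C=C(/C)[C@@H](O)[C@H]3O[C@@]3(C)CC[C@@H](OC(=O)/C(C)=C\C)[C@@H]12 | target

**Step count and risks**
Total steps: 12. Longest linear sequence: 10 (steps 1–4, then 7–12).

Step 9 (the new annulation) is the most likely to fail. The Mitsunobu step could give SN2′ or elimination products on the allylic epoxy carbinol. The enolate alkylation of an unactivated oxirane through an ester tether may be slow or go 6-endo. The freed C9–OH could attack the C5–C6 oxirane or translactonise. The fallback uses known chemistry. Starting from 15, Mitsunobu esterification with (diethoxyphosphoryl)acetic acid (PPh3, DIAD) gives the inverted phosphonoacetate F1. NaH in THF (0 → 40 °C) then closes the ring by intramolecular 5-exo alkylation of the stabilised carbanion on the oxirane, giving the α-phosphono lactone F2. Horner–Wadsworth–Emmons methylenation with paraformaldehyde in the same flask gives 18, where the route resumes.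

Step 12 is the second risk. The macrocyclic transition state may override Felkin control at C4, and divalent chromium may partly reduce the epoxy aldehyde. In the fallback, C4 is set by reduction instead of by addition. Starting from 23, the ring closure is run without relying on its selectivity and gives 25 together with its C4 epimer F3. The mixture is oxidised with Dess–Martin periodinane (NaHCO3, CH2Cl2) to the macrocyclic epoxy enone F4. Chelation-controlled 1,2-reduction with Zn(BH4)2 (Et2O, −30 °C) then delivers hydride anti to the oxirane and returns the erythro alcohol 25.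

Step 7 is the third risk. The β-iodo enal can undergo addition–elimination, and the alkenylzinc transfer may be slow or poorly selective. The fallback builds the E alkene by alkynylation and reduction. Starting from 7 and 11, Me2Zn/ProPhenol-catalysed asymmetric alkynylation (the ligand antipode that adds to the Si face) gives the propargylic alcohol F5. Hydroxyl-directed trans-reduction with NaAlH2(OCH2CH2OMe)2 (THF, −20 °C, protic quench) then gives the E allylic alcohol 14, where the route resumes.

**Further compounds**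
F1 | step 9 | (1S,2Z)-3-iodo-1-[(2S,3R)-3-(2-{(2S,3R)-2-methyl-3-[(triethylsilyloxy)methyl]oxiran-2-yl}ethyl)oxiran-2-yl]but-2-en-1-yl (diethoxyphosphoryl)acetate | CCOP(=O)(OCC)CC(=O)O[C@@H](/C=C(/C)I)[C@H]1O[C@@H]1CC[C@]2(C)O[C@@H]2CO[Si](CC)(CC)CC
F2 | step 9 | α-(diethoxyphosphoryl) analogue of lactone 18 (P-bearing carbon as a mixture) | CCOP(=O)(OCC)C1C(=O)O[C@@H](/C=C(/C)I)[C@H]1[C@H](O)CC[C@]2(C)O[C@@H]2CO[Si](CC)(CC)CC
F3 | step 12 | C4 epimer (4S) of 25 | C=C1C(=O)O[C@H]2/C=C(/C)[C@H](O)[C@H]3O[C@@]3(C)CC[C@@H](OC(=O)/C(C)=C\C)[C@@H]12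
F4 | step 12 | C4 ketone (epoxy enone) of 25 | C=C1C(=O)O[C@H]2/C=C(/C)C(=O)[C@H]3O[C@@]3(C)CC[C@@H](OC(=O)/C(C)=C\C)[C@@H]12
F5 | step 7 | (2Z,4R)-2-iodo-8-[(2S,3R)-2-methyl-3-{[(triethylsilyl)oxy]methyl}oxiran-2-yl]oct-2-en-5-yn-4-ol | O[C@H](/C=C(/C)I)C#CCC[C@]1(C)O[C@@H]1CO[Si](CC)(CC)CC
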